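**Strategy.** The flavone is cut through ring C at three bonds: C4a–C4, C4–C3 and O1–C2. The feature used is that the pyranone holds one carbonyl carbon, C4, set between ring A carbon C4a (next to the oxygen-bearing C8a) and the two-carbon unit C3–C2 that holds ring B. C4 can therefore come from CO, C3–C2 from a terminal alkyne and O1 from a phenol. A palladium-catalysed carbonylative coupling of a 2-iodophenol with an arylacetylene, followed in the same flask by 6-endo closure of the phenol oxygen onto C2, builds ring C in one operation. The precursors are 2-iodo-3,5-bis(silyloxy)phenol and the fully substituted, silyl-protected (R)-configured ring B acetylene.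

Key step: step 14

Remarks on the chemistry:
- The target stereocentre is (R) (O > isopropenyl > CH2Ar > H). It is taken from methyl (R)-glycidate, whose C2–O bond is never broken. The ester carbon and the isopropenyl carbon that replaces it both rank between O and CH2Ar, so the descriptor stays (R) throughout.
- The dimethylpropargyl ether must be semi-hydrogenated before the Claisen step; heating the alkyne itself would give a chromene instead of the prenyl phenol.
- Organometallic steps are written with a water quench, so magnesium and lithium end as hydroxide salts.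
- TBS = tert-butyldimethylsilyl.

**Route**

Step 1
Reactants: 1 3-bromo-4-hydroxybenzaldehyde; 2 3-chloro-3-methylbut-1-yne
Product: 3 3-bromo-4-[(2-methylbut-3-yn-2-yl)oxy]benzaldehyde
Conditions: 2 (1.3 equiv), DBU, CuCl2 (cat.), MeCN, 0 °C → rt
Reagents that add atoms: none
Why: Copper-catalysed Williamson-type O-alkylation of a phenol with a tertiary propargylic chloride, which works best with acidic, electron-poor phenols such as 1, should give the 1,1-dimethylpropargyl aryl ether.

Step 2
Reactants: 3 3-bromo-4-[(2-methylbut-3-yn-2-yl)oxy]benzaldehyde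
Product: 4 3-bromo-4-[(2-methylbut-3-en-2-yl)oxy]benzaldehyde
Conditions: H2 (1 atm), Pd/CaCO3 poisoned with Pb(OAc)2, quinoline, EtOAc, rt
Reagents that add atoms: none
Why: Lindlar semi-hydrogenation should stop at the terminal alkene and leave the aryl bromide and the aldehyde alone.

Step 3
Reactants: 4 3-bromo-4-[(2-methylbut-3-en-2-yl)oxy]benzaldehyde
Product: 5 3-bromo-4-hydroxy-5-(3-methylbut-2-en-1-yl)benzaldehyde
Conditions: xylenes, 135 °C
Reagents that add atoms: none
Why: The aromatic Claisen rearrangement, a [3,3] sigmatropic shift, can only deliver the allyl terminus to the one free ortho carbon (C5), and so turns the 1,1-dimethylallyl ether into the prenyl phenol after tautomerisation.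

Step 4
Reactants: 5 3-bromo-4-hydroxy-5-(3-methylbut-2-en-1-yl)benzaldehyde
Product: 6 3-bromo-4-[(tert-butyldimethylsilyl)oxy]-5-(3-methylbut-2-en-1-yl)benzaldehyde
Conditions: TBSCl, imidazole, DMF, rt
Reagents that add atoms: tert-butyldimethylsilyl chloride, CC(C)(C)[Si](C)(C)Cl
Why: Imidazole-promoted silyl ether formation caps the phenol with the group that is kept to the end and removed by fluoride, so no acid is ever needed near the prenyl group.

Step 5
Reactants: 6 3-bromo-4-[(tert-butyldimethylsilyl)oxy]-5-(3-methylbut-2-en-1-yl)benzaldehyde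
Product: 7 [2-bromo-4-(dimethoxymethyl)-6-(3-methylbut-2-en-1-yl)phenoxy](tert-butyl)dimethylsilane
Conditions: HC(OMe)3, PPTS (cat.), MeOH, rt; then Et3N
Reagents that add atoms: trimethyl orthoformate, COC(OC)OC; methanol, CO
Why: Orthoformate-driven acetalisation under a weak acid masks the aldehyde against the organomagnesium reagents of steps 6 and 8, and should leave the aryl silyl ether and the prenyl group intact.

Step 6
Reactants: 7 [2-bromo-4-(dimethoxymethyl)-6-(3-methylbut-2-en-1-yl)phenoxy](tert-butyl)dimethylsilane; 8 methyl (2R)-oxirane-2-carboxylate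
Product: 10 methyl (2R)-3-{2-[(tert-butyldimethylsilyl)oxy]-5-(dimethoxymethyl)-3-(3-methylbut-2-en-1-yl)phenyl}-2-hydroxypropanoate, via arylmagnesium bromide 9 (not isolated)
Conditions: Mg, LiCl, THF, rt; then CuI (10 mol%), 8 (1.2 equiv), THF, −40 °C → −20 °C; then H2O
Reagents that add atoms: none
Why: Grignard formation followed by copper-catalysed SN2 opening of the epoxide at its unsubstituted carbon C3 should give the α-hydroxy ester with the (R) centre of 8 carried over unchanged, because the cuprate opens the epoxide at −40 °C faster than the Grignard reagent adds to the ester, and an arylmagnesium species is far less prone to O→C silyl migration than an aryllithium.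

Step 7
Reactants: 10 methyl (2R)-3-{2-[(tert-butyldimethylsilyl)oxy]-5-(dimethoxymethyl)-3-(3-methylbut-2-en-1-yl)phenyl}-2-hydroxypropanoate
Product: 11 methyl (2R)-2-[(tert-butyldimethylsilyl)oxy]-3-{2-[(tert-butyldimethylsilyl)oxy]-5-(dimethoxymethyl)-3-(3-methylbut-2-en-1-yl)phenyl}propanoate
Conditions: TBSCl, imidazole, DMAP (cat.), DMF, rt
Reagents that add atoms: tert-butyldimethylsilyl chloride, CC(C)(C)[Si](C)(C)Cl
Why: Silyl ether formation with the chloride and imidazole is chosen over the silyl triflate, which would attack the dimethyl acetal, and protects the carbinol for all later steps.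

Step 8
Reactants: 11 methyl (2R)-2-[(tert-butyldimethylsilyl)oxy]-3-{2-[(tert-butyldimethylsilyl)oxy]-5-(dimethoxymethyl)-3-(3-methylbut-2-en-1-yl)phenyl}propanoate
Product: 13 (3R)-3-[(tert-butyldimethylsilyl)oxy]-4-{2-[(tert-butyldimethylsilyl)oxy]-5-(dimethoxymethyl)-3-(3-methylbut-2-en-1-yl)phenyl}butan-2-one, via Weinreb amide 12 (not isolated)
Conditions: MeNHOMe·HCl, iPrMgCl, THF, −20 °C; then MeMgBr, 0 °C; then H2O
Reagents that add atoms: methylmagnesium bromide, C[Mg]Br; N,O-dimethylhydroxylamine hydrochloride, CNOC.Cl (its atoms stay only in intermediate 12)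
Why: The ester is converted by the chloromagnesium amide into the Weinreb amide, whose chelated tetrahedral adduct with MeMgBr collapses to the methyl ketone only on work-up, so a Weinreb ketone synthesis should give 13 without over-addition and without touching the silyloxy-bearing centre.

Step 9
Reactants: 13 (3R)-3-[(tert-butyldimethylsilyl)oxy]-4-{2-[(tert-butyldimethylsilyl)oxy]-5-(dimethoxymethyl)-3-(3-methylbut-2-en-1-yl)phenyl}butan-2-one
Product: 14 tert-butyl{2-[(2R)-2-[(tert-butyldimethylsilyl)oxy]-3-methylbut-3-en-1-yl]-4-(dimethoxymethyl)-6-(3-methylbut-2-en-1-yl)phenoxy}dimethylsilane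
Conditions: Ph3PCH3Br (1.5 equiv), KOtBu (1.4 equiv), THF, 0 °C
Reagents that add atoms: methyltriphenylphosphonium bromide, C[P+](c1ccccc1)(c1ccccc1)c1ccccc1.[Br-]
Why: Wittig methylenation of the methyl ketone with a salt-free ylide at 0 °C should be faster than enolisation, so the isopropenyl group is formed without epimerising the adjacent (R) centre.

Step 10
Reactants: 14 tert-butyl{2-[(2R)-2-[(tert-butyldimethylsilyl)oxy]-3-methylbut-3-en-1-yl]-4-(dimethoxymethyl)-6-(3-methylbut-2-en-1-yl)phenoxy}dimethylsilane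
Product: 15 4-[(tert-butyldimethylsilyl)oxy]-3-[(2R)-2-[(tert-butyldimethylsilyl)oxy]-3-methylbut-3-en-1-yl]-5-(3-methylbut-2-en-1-yl)benzaldehyde
Conditions: PPTS (cat.), acetone/H2O, rt
Reagents that add atoms: water, O
Why: Acetal hydrolysis is easy here because the para-silyloxy group stabilises the benzylic oxocarbenium ion, so a weak acid suffices and both silyl ethers and both alkenes should survive.

Step 11
Reactants: 15 4-[(tert-butyldimethylsilyl)oxy]-3-[(2R)-2-[(tert-butyldimethylsilyl)oxy]-3-methylbut-3-en-1-yl]-5-(3-methylbut-2-en-1-yl)benzaldehyde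
Product: 16 tert-butyl{2-[(2R)-2-[(tert-butyldimethylsilyl)oxy]-3-methylbut-3-en-1-yl]-4-ethynyl-6-(3-methylbut-2-en-1-yl)phenoxy}dimethylsilane
Conditions: Me3SiCHN2, LiN(iPr)2, THF, −78 °C → rt; then H2O
Reagents that add atoms: (trimethylsilyl)diazomethane, C[Si](C)(C)C=[N+]=[N-]
Why: The Colvin rearrangement (addition of lithiated trimethylsilyldiazomethane, Peterson-type elimination, loss of N2 and 1,2-shift of the alkylidene carbene) homologates an aryl aldehyde to the terminal alkyne in one step and avoids the carbonate/methanol medium that would cleave the aryl silyl ether.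

Step 12
Reactants: 17 phloroglucinol
Product: 18 3,5-bis[(tert-butyldimethylsilyl)oxy]phenol
Conditions: TBSCl (2.0 equiv), imidazole, DMF, 0 °C → rt
Reagents that add atoms: tert-butyldimethylsilyl chloride, CC(C)(C)[Si](C)(C)Cl
Why: Silyl ether formation on three equivalent hydroxyls with two equivalents of chloride should give the bis-ether as the main product, the mono- and tris-ethers being separable and recyclable.

Step 13
Reactants: 18 3,5-bis[(tert-butyldimethylsilyl)oxy]phenol
Product: 19 2-iodo-3,5-bis[(tert-butyldimethylsilyl)oxy]phenol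
Conditions: NIS (1.0 equiv), CH2Cl2, −20 °C → 0 °C, dark
Reagents that add atoms: N-iodosuccinimide, O=C1CCC(=O)N1I
Why: In this electrophilic aromatic iodination the free hydroxyl is the strongest activator and the carbon para to it is flanked by two bulky silyloxy groups, so iodine should enter ortho to the hydroxyl at C2.

Step 14
Reactants: 19 2-iodo-3,5-bis[(tert-butyldimethylsilyl)oxy]phenol; 16 tert-butyl{2-[(2R)-2-[(tert-butyldimethylsilyl)oxy]-3-methylbut-3-en-1-yl]-4-ethynyl-6-(3-methylbut-2-en-1-yl)phenoxy}dimethylsilane; 20 carbon monoxide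
Product: 23 5,7-bis[(tert-butyldimethylsilyl)oxy]-2-{4-[(tert-butyldimethylsilyl)oxy]-3-[(2R)-2-[(tert-butyldimethylsilyl)oxy]-3-methylbut-3-en-1-yl]-5-(3-methylbut-2-en-1-yl)phenyl}-4H-chromen-4-one, via ynone 21 (not isolated), via enaminone 22 (not isolated)
Conditions: PdCl2(PPh3)2 (5 mol%), CO (20 bar), Et2NH, 100 °C, autoclave, no copper salt
Reagents that add atoms: none
Why: Oxidative addition of the C–I bond of 19 to zerovalent palladium (generated in situ from PdCl2(PPh3)2) is followed by migratory insertion of CO, and the aroyl–palladium intermediate takes up the acetylide of 16 and releases ynone 21 by reductive elimination, which creates C4a–C4 and C4–C3. Et2NH then adds to the ynone to give enaminone 22, and the phenol oxygen attacks the amine-bearing carbon C2 and expels Et2NH, a 6-endo addition–elimination that forms O1–C2 and closes ring C. The closest known reaction type is the palladium-catalysed carbonylative annulation of 2-iodophenols with terminal alkynes to flavones. No stereocentre is created, and the silylated (R)-carbinol lies far from the reacting atoms and is not touched. The step needs carbonylative coupling to beat direct alkynylation (which would end in a 2-arylbenzofuran) and 6-endo closure to beat 5-exo closure (aurone); the electron-rich aryl group of 19 shifts easily onto CO under 20 bar in the absence of copper, and the amine adduct has C2 as its only electrophilic carbon. The alkyne terminus is flanked by two unsubstituted ring B positions, so its transfer to palladium is sterically easy, and any loss of an aryl silyl group in the hot amine is harmless because step 15 removes them all.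

Step 15
Reactants: 23 5,7-bis[(tert-butyldimethylsilyl)oxy]-2-{4-[(tert-butyldimethylsilyl)oxy]-3-[(2R)-2-[(tert-butyldimethylsilyl)oxy]-3-methylbut-3-en-1-yl]-5-(3-methylbut-2-en-1-yl)phenyl}-4H-chromen-4-one
Product: 24 5,7-dihydroxy-2-{4-hydroxy-3-[(2R)-2-hydroxy-3-methylbut-3-en-1-yl]-5-(3-methylbut-2-en-1-yl)phenyl}-4H-chromen-4-one
Conditions: Bu4NF (6 equiv), AcOH (6 equiv), THF, 0 °C → rt
Reagents that add atoms: none
Why: Fluoride-driven desilylation, buffered with acetic acid so that neither free phenoxide nor strong acid is present, should remove all four silyl groups without cyclising the prenyl or hydroxy-isopropenyl side chain onto the neighbouring phenol.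

**Compound list**

1 | 3-bromo-4-hydroxybenzaldehyde | O=Cc1ccc(O)c(Br)c1 | starting material
2 | 3-chloro-3-methylbut-1-yne | CC(C)(Cl)C#C | starting material
3 | 3-bromo-4-[(2-methylbut-3-yn-2-yl)oxy]benzaldehyde | O=Cc1ccc(OC(C)(C)C#C)c(Br)c1 | intermediate
4 | 3-bromo-4-[(2-methylbut-3-en-2-yl)oxy]benzaldehyde | O=Cc1ccc(OC(C)(C)C=C)c(Br)c1 | intermediate
5 | 3-bromo-4-hydroxy-5-(3-methylbut-2-en-1-yl)benzaldehyde | O=Cc1cc(Br)c(O)c(CC=C(C)C)c1 | intermediate
6 | 3-bromo-4-[(tert-butyldimethylsilyl)oxy]-5-(3-methylbut-2-en-1-yl)benzaldehyde | O=Cc1cc(Br)c(O[Si](C)(C)C(C)(C)C)c(CC=C(C)C)c1 | intermediate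
7 | [2-bromo-4-(dimethoxymethyl)-6-(3-methylbut-2-en-1-yl)phenoxy](tert-butyl)dimethylsilane | COC(OC)c1cc(Br)c(O[Si](C)(C)C(C)(C)C)c(CC=C(C)C)c1 | intermediate
8 | methyl (2R)-oxirane-2-carboxylate (methyl (R)-glycidate) | COC(=O)[C@H]1CO1 | starting material
9 | {2-[(tert-butyldimethylsilyl)oxy]-5-(dimethoxymethyl)-3-(3-methylbut-2-en-1-yl)phenyl}magnesium bromide | COC(OC)c1cc([Mg]Br)c(O[Si](C)(C)C(C)(C)C)c(CC=C(C)C)c1 | intermediate (not isolated)
10 | methyl (2R)-3-{2-[(tert-butyldimethylsilyl)oxy]-5-(dimethoxymethyl)-3-(3-methylbut-2-en-1-yl)phenyl}-2-hydroxypropanoate | COC(=O)[C@H](O)Cc1cc(C(OC)OC)cc(CC=C(C)C)c1O[Si](C)(C)C(C)(C)C | intermediate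
11 | methyl (2R)-2-[(tert-butyldimethylsilyl)oxy]-3-{2-[(tert-butyldimethylsilyl)oxy]-5-(dimethoxymethyl)-3-(3-methylbut-2-en-1-yl)phenyl}propanoate | COC(=O)[C@H](O[Si](C)(C)C(C)(C)C)Cc1cc(C(OC)OC)cc(CC=C(C)C)c1O[Si](C)(C)C(C)(C)C | intermediate
12 | (2R)-2-[(tert-butyldimethylsilyl)oxy]-3-{2-[(tert-butyldimethylsilyl)oxy]-5-(dimethoxymethyl)-3-(3-methylbut-2-en-1-yl)phenyl}-N-methoxy-N-methylpropanamide | CON(C)C(=O)[C@H](O[Si](C)(C)C(C)(C)C)Cc1cc(C(OC)OC)cc(CC=C(C)C)c1O[Si](C)(C)C(C)(C)C | intermediate (not isolated)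
13 | (3R)-3-[(tert-butyldimethylsilyl)oxy]-4-{2-[(tert-butyldimethylsilyl)oxy]-5-(dimethoxymethyl)-3-(3-methylbut-2-en-1-yl)phenyl}butan-2-one | CC(=O)[C@H](O[Si](C)(C)C(C)(C)C)Cc1cc(C(OC)OC)cc(CC=C(C)C)c1O[Si](C)(C)C(C)(C)C | intermediate
14 | tert-butyl{2-[(2R)-2-[(tert-butyldimethylsilyl)oxy]-3-methylbut-3-en-1-yl]-4-(dimethoxymethyl)-6-(3-methylbut-2-en-1-yl)phenoxy}dimethylsilane | C=C(C)[C@H](O[Si](C)(C)C(C)(C)C)Cc1cc(C(OC)OC)cc(CC=C(C)C)c1O[Si](C)(C)C(C)(C)C | intermediate
15 | 4-[(tert-butyldimethylsilyl)oxy]-3-[(2R)-2-[(tert-butyldimethylsilyl)oxy]-3-methylbut-3-en-1-yl]-5-(3-methylbut-2-en-1-yl)benzaldehyde | C=C(C)[C@H](O[Si](C)(C)C(C)(C)C)Cc1cc(C=O)cc(CC=C(C)C)c1O[Si](C)(C)C(C)(C)C | intermediate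
16 | tert-butyl{2-[(2R)-2-[(tert-butyldimethylsilyl)oxy]-3-methylbut-3-en-1-yl]-4-ethynyl-6-(3-methylbut-2-en-1-yl)phenoxy}dimethylsilane (ring B arylacetylene) | C=C(C)[C@H](O[Si](C)(C)C(C)(C)C)Cc1cc(C#C)cc(CC=C(C)C)c1O[Si](C)(C)C(C)(C)C | intermediate
17 | phloroglucinol (benzene-1,3,5-triol) | Oc1cc(O)cc(O)c1 | starting material
18 | 3,5-bis[(tert-butyldimethylsilyl)oxy]phenol | Oc1cc(O[Si](C)(C)C(C)(C)C)cc(O[Si](C)(C)C(C)(C)C)c1 | intermediate
19 | 2-iodo-3,5-bis[(tert-butyldimethylsilyl)oxy]phenol | Oc1cc(O[Si](C)(C)C(C)(C)C)cc(O[Si](C)(C)C(C)(C)C)c1I | intermediate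
20 | carbon monoxide | [C-]#[O+] | starting material
21 | 1-{2-hydroxy-4,6-bis[(tert-butyldimethylsilyl)oxy]phenyl}-3-{4-[(tert-butyldimethylsilyl)oxy]-3-[(2R)-2-[(tert-butyldimethylsilyl)oxy]-3-methylbut-3-en-1-yl]-5-(3-methylbut-2-en-1-yl)phenyl}prop-2-yn-1-one | C=C(C)[C@H](O[Si](C)(C)C(C)(C)C)Cc1cc(C#CC(=O)c2c(O)cc(O[Si](C)(C)C(C)(C)C)cc2O[Si](C)(C)C(C)(C)C)cc(CC=C(C)C)c1O[Si](C)(C)C(C)(C)C | intermediate (not isolated)
22 | 3-(diethylamino)-1-{2-hydroxy-4,6-bis[(tert-butyldimethylsilyl)oxy]phenyl}-3-{4-[(tert-butyldimethylsilyl)oxy]-3-[(2R)-2-[(tert-butyldimethylsilyl)oxy]-3-methylbut-3-en-1-yl]-5-(3-methylbut-2-en-1-yl)phenyl}prop-2-en-1-one (alkene geometry not defined) | C=C(C)[C@H](O[Si](C)(C)C(C)(C)C)Cc1cc(C(=CC(=O)c2c(O)cc(O[Si](C)(C)C(C)(C)C)cc2O[Si](C)(C)C(C)(C)C)N(CC)CC)cc(CC=C(C)C)c1O[Si](C)(C)C(C)(C)C | intermediate (not isolated)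
23 | 5,7-bis[(tert-butyldimethylsilyl)oxy]-2-{4-[(tert-butyldimethylsilyl)oxy]-3-[(2R)-2-[(tert-butyldimethylsilyl)oxy]-3-methylbut-3-en-1-yl]-5-(3-methylbut-2-en-1-yl)phenyl}-4H-chromen-4-one (tetrakis-TBS ether of the target) | C=C(C)[C@H](O[Si](C)(C)C(C)(C)C)Cc1cc(-c2cc(=O)c3c(O[Si](C)(C)C(C)(C)C)cc(O[Si](C)(C)C(C)(C)C)cc3o2)cc(CC=C(C)C)c1O[Si](C)(C)C(C)(C)C | intermediate
24 | 5,7-dihydroxy-2-{4-hydroxy-3-[(2R)-2-hydroxy-3-methylbut-3-en-1-yl]-5-(3-methylbut-2-en-1-yl)phenyl}-4H-chromen-4-one | C=C(C)[C@H](O)Cc1cc(-c2cc(=O)c3c(O)cc(O)cc3o2)cc(CC=C(C)C)c1O | target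

**Step count**

Total: 15 steps. Longest linear sequence: 13 steps (steps 1–11, then 14 and 15); the ring A branch is steps 12–13.

**Steps most likely to fail**

1. Step 14. Direct alkynylation of the aryl–palladium species may outrun CO insertion, which would lead on to a 2-arylbenzofuran. The amine may also trap the aroyl–palladium species as an amide. Fallback: the same ynone is reached without palladium or CO, with C4 bought in as an aldehyde carbon. Commercial 2,4,6-trihydroxybenzaldehyde is silylated twice (TBSCl, imidazole, DMF), the hydroxyl hydrogen-bonded to the aldehyde staying free, to give 2-hydroxy-4,6-bis[(tert-butyldimethylsilyl)oxy]benzaldehyde F1. Setting out from alkyne 16, deprotonation with n-BuLi (THF, −78 °C) and addition to the lithium phenoxide of F1 (made with LiN(SiMe3)2) should give 1-{2-hydroxy-4,6-bis[(tert-butyldimethylsilyl)oxy]phenyl}-3-{4-[(tert-butyldimethylsilyl)oxy]-3-[(2R)-2-[(tert-butyldimethylsilyl)oxy]-3-methylbut-3-en-1-yl]-5-(3-methylbut-2-en-1-yl)phenyl}prop-2-yn-1-ol F2 as a mixture of carbinol epimers. F2 is oxidised at once with MnO2 in CH2Cl2, and the route is rejoined at ynone 21. Stirring 21 in Et2NH/EtOH then takes it through enaminone 22 to 23, as in the second half of step 14.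

2. Step 6. The arylmagnesium reagent may add to the ester carbonyl in competition with epoxide opening, bromide may open the epoxide, or the silyl group may migrate from oxygen to carbon in the ortho-silyloxy arylmetal. Fallback: the ester is replaced by a carboxylate, which does not accept the Grignard reagent. Setting out from 8, saponification (KOH, EtOH, 0 °C) gives potassium (2R)-oxirane-2-carboxylate F3. The arylmagnesium bromide 9, made from 7 as before, opens F3 at C3 under CuI catalysis in THF at −20 °C. The crude salt potassium (2R)-3-{2-[(tert-butyldimethylsilyl)oxy]-5-(dimethoxymethyl)-3-(3-methylbut-2-en-1-yl)phenyl}-2-hydroxypropanoate F4 is not acidified, so the acetal is spared; it is methylated directly with MeI in DMF. This returns to the route at 10.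

3. Step 13. Iodination may be poorly selective between the carbon ortho and the carbon para to the free hydroxyl, and a second iodination may follow. Fallback: the order is reversed so that symmetry, not substituent direction, fixes the iodine position. Setting out from 17, iodination (I2, NaHCO3, THF/H2O, 0 °C) can give only one mono-iodide, 2-iodobenzene-1,3,5-triol F5, because all three ring CH positions are equivalent. Bis-silylation (TBSCl 2 equiv, imidazole, DMF, 0 °C) should then take the unhindered hydroxyl para to iodine and one of the two equivalent flanking hydroxyls. This returns to the route at 19.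

**Further compounds**

F1 | step 14 | 2-hydroxy-4,6-bis[(tert-butyldimethylsilyl)oxy]benzaldehyde | O=Cc1c(O)cc(O[Si](C)(C)C(C)(C)C)cc1O[Si](C)(C)C(C)(C)C
F2 | step 14 | 1-{2-hydroxy-4,6-bis[(tert-butyldimethylsilyl)oxy]phenyl}-3-{4-[(tert-butyldimethylsilyl)oxy]-3-[(2R)-2-[(tert-butyldimethylsilyl)oxy]-3-methylbut-3-en-1-yl]-5-(3-methylbut-2-en-1-yl)phenyl}prop-2-yn-1-ol (carbinol epimers) | C=C(C)[C@H](O[Si](C)(C)C(C)(C)C)Cc1cc(C#CC(O)c2c(O)cc(O[Si](C)(C)C(C)(C)C)cc2O[Si](C)(C)C(C)(C)C)cc(CC=C(C)C)c1O[Si](C)(C)C(C)(C)C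
F3 | step 6 | potassium (2R)-oxirane-2-carboxylate | [K+].[O-]C(=O)[C@H]1CO1
F4 | step 6 | potassium (2R)-3-{2-[(tert-butyldimethylsilyl)oxy]-5-(dimethoxymethyl)-3-(3-methylbut-2-en-1-yl)phenyl}-2-hydroxypropanoate | [K+].[O-]C(=O)[C@H](O)Cc1cc(C(OC)OC)cc(CC=C(C)C)c1O[Si](C)(C)C(C)(C)C
F5 | step 13 | 2-iodobenzene-1,3,5-triol | Oc1cc(O)c(I)c(O)c1
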